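The route rests on cutting the pyran ring C of the 3,4-diarylchroman (O1, C2, C3, C4, C4a, C8a, fused to ring A) at C2–C3 and C4–C4a. The key step exploits the fact that C3 and C4 carry two aryl groups of unequal donor strength: in an (E)-stilbene, ring E (2-methoxy, 4-benzyloxy) out-donates carbonate-masked ring B, so a ring A aryloxymethyl cation bonds to C3 and the C4 cation closes back onto ring A. One operation thus builds the pyran, two C–C bonds and the trans C3/C4 pair under a chiral counter-anion. The stilbene already contains the enantiopure isoflavan unit on ring E, set by auxiliary alkylation; its partner is 3-(benzyloxy)phenoxymethyl acetate.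

Key step: step 16

Remark (assumption): the catalyst enantiomer that delivers (3R,4S) cannot be predicted and is to be fixed by trial. Locants C2–C8a and rings A and C refer to the 3,4-diarylchroman, ring B to its catechol ring, ring E to the central arene, and "isoflavan unit" to the second chroman on ring E.

Step 1
Reactants: 1 3-(benzyloxy)phenol
Product: 2 3-(benzyloxy)phenoxymethyl acetate
Conditions: BrCH2OAc, Ag2O, 4 Å MS, MeCN, rt
Reagents that add atoms: bromomethyl acetate, CC(=O)OCBr
Why: Silver-assisted Williamson-type O-alkylation of a phenol with an α-halo ether is the standard way to acetoxymethyl ethers and leaves the benzyl ether untouched.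

Step 2
Reactants: 3 2,3-dihydroxy-4-methoxybenzaldehyde
Product: 4 3-methoxy-6-vinylbenzene-1,2-diol
Conditions: Ph3PCH3Br (3.5 equiv), KOt-Bu (3.4 equiv), THF, 0 °C → rt; NH4Cl (aq); used at once
Reagents that add atoms: methyltriphenylphosphonium bromide, [Br-].C[P+](c1ccccc1)(c1ccccc1)c1ccccc1
Why: Wittig methylenation with excess ylide, in which two equivalents only deprotonate the catechol and the third olefinates the aldehyde, is routine for hydroxybenzaldehydes.

Step 3
Reactants: 4 3-methoxy-6-vinylbenzene-1,2-diol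
Product: 5 4-methoxy-7-vinyl-1,3-benzodioxol-2-one
Conditions: 1,1'-carbonyldiimidazole, CH2Cl2, 0 °C → rt
Reagents that add atoms: 1,1'-carbonyldiimidazole, O=C(n1ccnc1)n1ccnc1
Why: Carbonylation of a catechol closes the five-membered cyclic carbonate under neutral conditions that spare the electron-rich styrene, and it is placed after the ylide step, which the carbonate would not survive.

Step 4
Reactants: 6 methyl 2-(3,5-dihydroxyphenyl)acetate
Product: 7 methyl 2-[3-(benzyloxy)-5-hydroxyphenyl]acetate
Conditions: BnBr (1.0 equiv), K2CO3, acetone, reflux; diol recovered and recycled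
Reagents that add atoms: benzyl bromide, BrCc1ccccc1
Why: Williamson mono-etherification of the symmetric resorcinol with one equivalent of halide gives the mono ether as the main part of a separable statistical mixture.

Step 5
Reactants: 7 methyl 2-[3-(benzyloxy)-5-hydroxyphenyl]acetate
Product: 8 methyl 2-[3-acetoxy-5-(benzyloxy)phenyl]acetate
Conditions: Ac2O, pyridine, DMAP (cat.), CH2Cl2, rt
Reagents that add atoms: acetic anhydride, CC(=O)OC(C)=O
Why: Acetylation turns the second oxygen into a weak director, so that the benzyloxy group alone steers the next aromatic substitution.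

Step 6
Reactants: 8 methyl 2-[3-acetoxy-5-(benzyloxy)phenyl]acetate
Product: 9 methyl 2-[3-acetoxy-5-(benzyloxy)-2-bromophenyl]acetate
Conditions: NBS (1.0 equiv), MeCN, 0 °C → rt
Reagents that add atoms: N-bromosuccinimide, O=C1CCC(=O)N1Br
Why: Electrophilic aromatic bromination with NBS in MeCN goes para to the ether oxygen, which is the ring carbon between the acetoxy group and the side chain, and not para to the deactivated acetoxy group.

Step 7
Reactants: 9 methyl 2-[3-acetoxy-5-(benzyloxy)-2-bromophenyl]acetate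
Product: 11 2-[5-(benzyloxy)-2-bromo-3-methoxyphenyl]acetic acid, via bromo hydroxy acid 10 (not isolated)
Conditions: NaOH (aq), MeOH/THF, rt; Me2SO4, 0 °C → rt; NaOH, 50 °C; then HCl
Reagents that add atoms: dimethyl sulfate, COS(=O)(=O)OC; sodium hydroxide, [Na+].[OH-]
Why: Saponification frees phenoxide and carboxylate, Haworth-type methylation in aqueous base alkylates the phenoxide selectively, and the final warm hold with base destroys excess reagent and returns any methyl ester to the acid.

Step 8
Reactants: 11 2-[5-(benzyloxy)-2-bromo-3-methoxyphenyl]acetic acid; 12 (R)-4-benzyl-2-oxazolidinone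
Product: 14 (R)-4-benzyl-3-{2-[5-(benzyloxy)-2-bromo-3-methoxyphenyl]acetyl}oxazolidin-2-one, via mixed pivalic anhydride 13 (not isolated)
Conditions: t-BuCOCl, Et3N, THF, −20 °C; then 12, LiCl, rt
Reagents that add atoms: pivaloyl chloride, CC(C)(C)C(Cl)=O (its acyl group stays only in intermediate 13)
Why: N-Acylation of the oxazolidinone through the mixed pivalic anhydride with LiCl and Et3N is the standard one-pot entry to the imides used in Evans alkylation.

Step 9
Reactants: 15 4-(benzyloxy)-2-hydroxybenzaldehyde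
Product: 16 4-(benzyloxy)-2-(tert-butyldimethylsilyloxy)benzaldehyde
Conditions: t-BuMe2SiCl, imidazole, DMF, rt
Reagents that add atoms: tert-butyldimethylsilyl chloride, CC(C)(C)[Si](C)(C)Cl
Why: Standard phenol silylation masks the oxygen that later closes the isoflavan pyran and is orthogonal to the benzyl ethers.

Step 10
Reactants: 16 4-(benzyloxy)-2-(tert-butyldimethylsilyloxy)benzaldehyde
Product: 17 [4-(benzyloxy)-2-(tert-butyldimethylsilyloxy)phenyl]methanol
Conditions: NaBH4, THF/MeOH, 0 °C, short contact; NH4Cl (aq)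
Reagents that add atoms: none
Why: Borohydride reduction of the aldehyde is chemoselective, and cold, brief conditions with a buffered quench limit silyl migration to the new alkoxide.

Step 11
Reactants: 17 [4-(benzyloxy)-2-(tert-butyldimethylsilyloxy)phenyl]methanol
Product: 18 4-(benzyloxy)-1-(bromomethyl)-2-(tert-butyldimethylsilyloxy)benzene
Conditions: CBr4, PPh3, CH2Cl2, 0 °C; short filtration, used at once
Reagents that add atoms: carbon tetrabromide, BrC(Br)(Br)Br
Why: The Appel reaction converts the electron-rich benzylic alcohol to the bromide under neutral conditions, and the labile halide is not stored.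

Step 12
Reactants: 14 (R)-4-benzyl-3-{2-[5-(benzyloxy)-2-bromo-3-methoxyphenyl]acetyl}oxazolidin-2-one; 18 4-(benzyloxy)-1-(bromomethyl)-2-(tert-butyldimethylsilyloxy)benzene
Product: 19 (R)-4-benzyl-3-{(R)-2-[5-(benzyloxy)-2-bromo-3-methoxyphenyl]-3-[4-(benzyloxy)-2-(tert-butyldimethylsilyloxy)phenyl]propanoyl}oxazolidin-2-one
Conditions: NaN(SiMe3)2 (1.05 equiv), THF, −78 °C; then 18, −78 → −30 °C
Reagents that add atoms: none
Why: In this Evans asymmetric alkylation the chelated sodium Z-enolate is attacked by the benzylic bromide on the face away from the 4-benzyl group, which with the (R)-auxiliary gives the (R) α-carbon, the future C3 of the isoflavan unit.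

Step 13
Reactants: 19 (R)-4-benzyl-3-{(R)-2-[5-(benzyloxy)-2-bromo-3-methoxyphenyl]-3-[4-(benzyloxy)-2-(tert-butyldimethylsilyloxy)phenyl]propanoyl}oxazolidin-2-one
Product: 20 (R)-2-[5-(benzyloxy)-2-bromo-3-methoxyphenyl]-3-[4-(benzyloxy)-2-(tert-butyldimethylsilyloxy)phenyl]propan-1-ol
Conditions: LiBH4, MeOH (1.5 equiv), THF, 0 °C
Reagents that add atoms: none
Why: Reductive removal of the auxiliary attacks the exocyclic imide carbonyl and gives the primary alcohol without touching the stereocenter, the aryl bromide or the silyl ether.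

Step 14
Reactants: 20 (R)-2-[5-(benzyloxy)-2-bromo-3-methoxyphenyl]-3-[4-(benzyloxy)-2-(tert-butyldimethylsilyloxy)phenyl]propan-1-ol
Product: 23 (R)-7-(benzyloxy)-3-[5-(benzyloxy)-2-bromo-3-methoxyphenyl]chroman, via silyl ether mesylate 21 (not isolated), via phenol mesylate 22 (not isolated)
Conditions: MsCl, Et3N, THF, 0 °C; then Bu4NF, THF, 0 °C → rt
Reagents that add atoms: methanesulfonyl chloride, CS(Cl)(=O)=O (its sulfonyl group stays only in intermediates 21 and 22)
Why: Mesylation and fluoride desilylation release a phenoxide that closes the pyran by intramolecular Williamson etherification (6-exo-tet) at the primary carbon, so the neighbouring stereocenter is not involved.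

Step 15
Reactants: 23 (R)-7-(benzyloxy)-3-[5-(benzyloxy)-2-bromo-3-methoxyphenyl]chroman; 5 4-methoxy-7-vinyl-1,3-benzodioxol-2-one
Product: 24 4-[(E)-2-{4-(benzyloxy)-2-[(3R)-7-(benzyloxy)chroman-3-yl]-6-methoxyphenyl}vinyl]-7-methoxy-1,3-benzodioxol-2-one
Conditions: Pd2(dba)3 (zerovalent palladium, 2.5 mol%), [HP(t-Bu)3]BF4 (10 mol%), Cy2NMe, dry dioxane, 70 °C
Reagents that add atoms: none
Why: The Mizoroki–Heck reaction under bulky trialkylphosphine catalysis handles hindered electron-rich aryl bromides, gives the E-stilbene by syn insertion and syn β-hydride elimination, and uses a tertiary amine that cannot aminolyse the carbonate.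

Step 16
Reactants: 24 4-[(E)-2-{4-(benzyloxy)-2-[(3R)-7-(benzyloxy)chroman-3-yl]-6-methoxyphenyl}vinyl]-7-methoxy-1,3-benzodioxol-2-one; 2 3-(benzyloxy)phenoxymethyl acetate
Product: 25 4-[(3R,4S)-7-(benzyloxy)-4-{4-(benzyloxy)-2-[(3R)-7-(benzyloxy)chroman-3-yl]-6-methoxyphenyl}chroman-3-yl]-7-methoxy-1,3-benzodioxol-2-one
Conditions: chiral confined imidodiphosphorimidate Brønsted acid (two 3,3'-diaryl-BINOL units, N-SO2CF3 groups; 5–10 mol%), 5 Å MS, toluene/CH2Cl2, −50 °C, slow addition of 2
Reagents that add atoms: none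
Why: Proposed new method: the chiral acid protonates the acetate of 2, acetic acid leaves, and the aryloxymethyl oxocarbenium ion, ion-paired with the chiral anion, is attacked at its CH2 carbon by the alkene carbon bearing ring B (C2–C3), after which the C4 benzylic cation is captured by ring A para to its benzyloxy group (C4–C4a) and the arenium ion returns the proton to the anion. The closest known reactions are the Lewis-acid oxa-Povarov annulation of aryl oxocarbenium ions with styrenes and confined-acid catalysis of oxocarbenium additions to alkenes. Ring C closes by intramolecular Friedel–Crafts alkylation through a chair-like six-membered transition state, the second half of a stepwise polar [4+2]. C3 is set in the first bond formation by the chiral anion, which selects the alkene face, and C4 follows because suprafacial addition across the E alkene with both aryl groups pseudo-equatorial leaves rings B and E trans. The step needs regioselectivity between the two alkene carbons (the 2-methoxy and 4-benzyloxy donors of ring E against carbonate-deactivated ring B), site selectivity on ring A (the para-directing benzyloxy group), and chemoselectivity against intermolecular Friedel–Crafts attack on spectator arenes (slow addition of 2 at low temperature).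

Step 17
Reactants: 25 4-[(3R,4S)-7-(benzyloxy)-4-{4-(benzyloxy)-2-[(3R)-7-(benzyloxy)chroman-3-yl]-6-methoxyphenyl}chroman-3-yl]-7-methoxy-1,3-benzodioxol-2-one
Product: 26 3-[(3R,4S)-7-(benzyloxy)-4-{4-(benzyloxy)-2-[(3R)-7-(benzyloxy)chroman-3-yl]-6-methoxyphenyl}chroman-3-yl]-6-methoxybenzene-1,2-diol
Conditions: K2CO3 (cat.), degassed MeOH/THF, 0 °C, Ar; AcOH quench
Reagents that add atoms: none
Why: Base-catalysed transesterification of the strained aryl carbonate with methanol is fast at 0 °C and frees the catechol while benzyl ethers and all stereocenters stay untouched.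

Step 18
Reactants: 26 3-[(3R,4S)-7-(benzyloxy)-4-{4-(benzyloxy)-2-[(3R)-7-(benzyloxy)chroman-3-yl]-6-methoxyphenyl}chroman-3-yl]-6-methoxybenzene-1,2-diol
Product: 27 3-[(3R,4S)-7-hydroxy-4-{4-hydroxy-2-[(3R)-7-hydroxychroman-3-yl]-6-methoxyphenyl}chroman-3-yl]-6-methoxybenzene-1,2-diol (CNP0227211.1)
Conditions: H2 (1 atm), Pd/C, THF/MeOH, rt
Reagents that add atoms: none
Why: Hydrogenolysis cleaves the three aryl benzyl ethers, the molecule holds no other hydrogenolysable C–O or C–halogen bond, and the neutral reducing medium protects the catechol.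

Compound list
1 | 3-(benzyloxy)phenol | Oc1cccc(OCc2ccccc2)c1 | starting material
2 | 3-(benzyloxy)phenoxymethyl acetate | CC(=O)OCOc1cccc(OCc2ccccc2)c1 | intermediate
3 | 2,3-dihydroxy-4-methoxybenzaldehyde | COc1ccc(C=O)c(O)c1O | starting material
4 | 3-methoxy-6-vinylbenzene-1,2-diol | COc1ccc(C=C)c(O)c1O | intermediate
5 | 4-methoxy-7-vinyl-1,3-benzodioxol-2-one | COc1ccc(C=C)c2OC(=O)Oc12 | intermediate
6 | methyl 2-(3,5-dihydroxyphenyl)acetate | COC(=O)Cc1cc(O)cc(O)c1 | starting material
7 | methyl 2-[3-(benzyloxy)-5-hydroxyphenyl]acetate | COC(=O)Cc1cc(O)cc(OCc2ccccc2)c1 | intermediate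
8 | methyl 2-[3-acetoxy-5-(benzyloxy)phenyl]acetate | COC(=O)Cc1cc(OC(C)=O)cc(OCc2ccccc2)c1 | intermediate
9 | methyl 2-[3-acetoxy-5-(benzyloxy)-2-bromophenyl]acetate | COC(=O)Cc1cc(OCc2ccccc2)cc(OC(C)=O)c1Br | intermediate
10 | 2-[5-(benzyloxy)-2-bromo-3-hydroxyphenyl]acetic acid (present as its disodium salt) | OC(=O)Cc1cc(OCc2ccccc2)cc(O)c1Br | intermediate
11 | 2-[5-(benzyloxy)-2-bromo-3-methoxyphenyl]acetic acid | COc1cc(OCc2ccccc2)cc(CC(O)=O)c1Br | intermediate
12 | (R)-4-benzyl-2-oxazolidinone | O=C1N[C@H](Cc2ccccc2)CO1 | starting material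
13 | 2-[5-(benzyloxy)-2-bromo-3-methoxyphenyl]acetic pivalic anhydride | COc1cc(OCc2ccccc2)cc(CC(=O)OC(=O)C(C)(C)C)c1Br | intermediate
14 | (R)-4-benzyl-3-{2-[5-(benzyloxy)-2-bromo-3-methoxyphenyl]acetyl}oxazolidin-2-one | COc1cc(OCc2ccccc2)cc(CC(=O)N2[C@H](Cc3ccccc3)COC2=O)c1Br | intermediate
15 | 4-(benzyloxy)-2-hydroxybenzaldehyde | O=Cc1ccc(OCc2ccccc2)cc1O | starting material
16 | 4-(benzyloxy)-2-(tert-butyldimethylsilyloxy)benzaldehyde | O=Cc1ccc(OCc2ccccc2)cc1O[Si](C)(C)C(C)(C)C | intermediate
17 | [4-(benzyloxy)-2-(tert-butyldimethylsilyloxy)phenyl]methanol | OCc1ccc(OCc2ccccc2)cc1O[Si](C)(C)C(C)(C)C | intermediate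
18 | 4-(benzyloxy)-1-(bromomethyl)-2-(tert-butyldimethylsilyloxy)benzene | BrCc1ccc(OCc2ccccc2)cc1O[Si](C)(C)C(C)(C)C | intermediate
19 | (R)-4-benzyl-3-{(R)-2-[5-(benzyloxy)-2-bromo-3-methoxyphenyl]-3-[4-(benzyloxy)-2-(tert-butyldimethylsilyloxy)phenyl]propanoyl}oxazolidin-2-one | COc1cc(OCc2ccccc2)cc([C@@H](Cc2ccc(OCc3ccccc3)cc2O[Si](C)(C)C(C)(C)C)C(=O)N2[C@H](Cc3ccccc3)COC2=O)c1Br | intermediate
20 | (R)-2-[5-(benzyloxy)-2-bromo-3-methoxyphenyl]-3-[4-(benzyloxy)-2-(tert-butyldimethylsilyloxy)phenyl]propan-1-ol | COc1cc(OCc2ccccc2)cc([C@@H](Cc2ccc(OCc3ccccc3)cc2O[Si](C)(C)C(C)(C)C)CO)c1Br | intermediate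
21 | (R)-2-[5-(benzyloxy)-2-bromo-3-methoxyphenyl]-3-[4-(benzyloxy)-2-(tert-butyldimethylsilyloxy)phenyl]propyl methanesulfonate | COc1cc(OCc2ccccc2)cc([C@@H](Cc2ccc(OCc3ccccc3)cc2O[Si](C)(C)C(C)(C)C)COS(C)(=O)=O)c1Br | intermediate
22 | (R)-2-[5-(benzyloxy)-2-bromo-3-methoxyphenyl]-3-[4-(benzyloxy)-2-hydroxyphenyl]propyl methanesulfonate (present as its phenoxide) | COc1cc(OCc2ccccc2)cc([C@@H](Cc2ccc(OCc3ccccc3)cc2O)COS(C)(=O)=O)c1Br | intermediate
23 | (R)-7-(benzyloxy)-3-[5-(benzyloxy)-2-bromo-3-methoxyphenyl]chroman | COc1cc(OCc2ccccc2)cc([C@@H]2COc3cc(OCc4ccccc4)ccc3C2)c1Br | intermediate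
24 | 4-[(E)-2-{4-(benzyloxy)-2-[(3R)-7-(benzyloxy)chroman-3-yl]-6-methoxyphenyl}vinyl]-7-methoxy-1,3-benzodioxol-2-one | COc1ccc(c2OC(=O)Oc12)/C=C/c1c(OC)cc(OCc2ccccc2)cc1[C@@H]1COc2cc(OCc3ccccc3)ccc2C1 | intermediate
25 | 4-[(3R,4S)-7-(benzyloxy)-4-{4-(benzyloxy)-2-[(3R)-7-(benzyloxy)chroman-3-yl]-6-methoxyphenyl}chroman-3-yl]-7-methoxy-1,3-benzodioxol-2-one | COc1ccc(c2OC(=O)Oc12)[C@@H]1COc2cc(OCc3ccccc3)ccc2[C@H]1c1c(OC)cc(OCc2ccccc2)cc1[C@@H]1COc2cc(OCc3ccccc3)ccc2C1 | intermediate
26 | 3-[(3R,4S)-7-(benzyloxy)-4-{4-(benzyloxy)-2-[(3R)-7-(benzyloxy)chroman-3-yl]-6-methoxyphenyl}chroman-3-yl]-6-methoxybenzene-1,2-diol | COc1ccc([C@@H]2COc3cc(OCc4ccccc4)ccc3[C@H]2c2c(OC)cc(OCc3ccccc3)cc2[C@@H]2COc3cc(OCc4ccccc4)ccc3C2)c(O)c1O | intermediate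
27 | 3-[(3R,4S)-7-hydroxy-4-{4-hydroxy-2-[(3R)-7-hydroxychroman-3-yl]-6-methoxyphenyl}chroman-3-yl]-6-methoxybenzene-1,2-diol (CNP0227211.1) | COc1ccc([C@@H]2COc3cc(O)ccc3[C@H]2c2c(OC)cc(O)cc2[C@@H]2COc3cc(O)ccc3C2)c(O)c1O | target

Total step count: 18
Longest linear sequence: 12 steps (steps 4–8 and 12–18, from 6 to 27)

Steps most likely to fail

Step 16. The chiral anion may give poor facial selectivity, the released acetic acid may stall turnover, or the oxocarbenium ion may be consumed by self-condensation before it meets the alkene. The fallback drops asymmetric catalysis and sets out from 2 and 24. A full equivalent of SnCl4 in CH2Cl2 at −78 °C would ionise the acetate and drive the annulation in the stoichiometric Lewis-acid oxa-Povarov mode, which is established for aryl oxocarbenium ions and styrenes. The E alkene still fixes the trans relation. Because the isoflavan centre is already (R), the two trans adducts are diastereomers and not enantiomers: 25 and its (3S,4R) isomer 4-[(3S,4R)-7-(benzyloxy)-4-{4-(benzyloxy)-2-[(3R)-7-(benzyloxy)chroman-3-yl]-6-methoxyphenyl}chroman-3-yl]-7-methoxy-1,3-benzodioxol-2-one F1. They would be separated by chromatography or crystallisation, so stereocontrol rests on separation through the resident centre instead of on the catalyst. The fallback returns to the route at 25.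

Step 15. Oxidative addition into the bromide flanked by two ortho substituents may be slow, and the temperature then needed may open the carbonate by base and trace water. The fallback sets out from 23 and replaces the Heck reaction by olefin metathesis, which needs no base in the presence of the carbonate. Suzuki–Miyaura vinylation of 23 (CH2=CHBF3K, PdCl2(dppf), Cs2CO3, THF/H2O, 80 °C) would give the ring E styrene (R)-7-(benzyloxy)-3-[5-(benzyloxy)-3-methoxy-2-vinylphenyl]chroman F2. Cross-metathesis of F2 with an excess of styrene 5, using RuCl2(H2IMes)(=CH-C6H4-2-O-i-Pr) (second-generation Hoveyda–Grubbs catalyst) in toluene at 60 °C, would give the E-stilbene; the hindered styrene F2 does not homodimerise. The fallback returns to the route at 24.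

Step 12. The electron-rich benzylic bromide 18 may decompose by ionisation and self-alkylation before the weakly nucleophilic aryl-stabilised enolate captures it, and the acidic α-aryl centre may partly epimerise. The fallback sets out from 11 and 15 and sets the isoflavan centre by catalytic asymmetric hydrogenation. Perkin–Oglialoro condensation of 11 with 15 (Ac2O, Et3N, 120 °C) would give the 3-arylcoumarin 7-(benzyloxy)-3-[5-(benzyloxy)-2-bromo-3-methoxyphenyl]-2H-chromen-2-one F3. Reduction with i-Bu2AlH (CH2Cl2, −78 → 0 °C) would open it to the allylic diol (Z)-2-[5-(benzyloxy)-2-bromo-3-methoxyphenyl]-3-[4-(benzyloxy)-2-hydroxyphenyl]prop-2-en-1-ol F4. Mitsunobu cyclisation (PPh3, DIAD, THF) would give 7-(benzyloxy)-3-[5-(benzyloxy)-2-bromo-3-methoxyphenyl]-2H-chromene F5. Hydrogenation of F5 with [Ir(cod)(L*)]BArF, a cationic complex of monovalent iridium with a chiral phosphine–oxazoline ligand L* (H2, 50 bar, CH2Cl2), with the ligand enantiomer chosen for (R), tolerates the aryl bromide. The fallback returns to the route at 23.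

Further compounds
F1 | step 16 | 4-[(3S,4R)-7-(benzyloxy)-4-{4-(benzyloxy)-2-[(3R)-7-(benzyloxy)chroman-3-yl]-6-methoxyphenyl}chroman-3-yl]-7-methoxy-1,3-benzodioxol-2-one | COc1ccc(c2OC(=O)Oc12)[C@H]1COc2cc(OCc3ccccc3)ccc2[C@@H]1c1c(OC)cc(OCc2ccccc2)cc1[C@@H]1COc2cc(OCc3ccccc3)ccc2C1
F2 | step 15 | (R)-7-(benzyloxy)-3-[5-(benzyloxy)-3-methoxy-2-vinylphenyl]chroman | C=Cc1c(OC)cc(OCc2ccccc2)cc1[C@@H]1COc2cc(OCc3ccccc3)ccc2C1
F3 | step 12 | 7-(benzyloxy)-3-[5-(benzyloxy)-2-bromo-3-methoxyphenyl]-2H-chromen-2-one | COc1cc(OCc2ccccc2)cc(-c2cc3ccc(OCc4ccccc4)cc3oc2=O)c1Br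
F4 | step 12 | (Z)-2-[5-(benzyloxy)-2-bromo-3-methoxyphenyl]-3-[4-(benzyloxy)-2-hydroxyphenyl]prop-2-en-1-ol | OC/C(=C\c1ccc(OCc2ccccc2)cc1O)c1cc(OCc2ccccc2)cc(OC)c1Br
F5 | step 12 | 7-(benzyloxy)-3-[5-(benzyloxy)-2-bromo-3-methoxyphenyl]-2H-chromene | COc1cc(OCc2ccccc2)cc(C2=Cc3ccc(OCc4ccccc4)cc3OC2)c1Br
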